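**Retrosynthetic overview**
1. Target 48 ⇒ bis-TBS ether 47 ⇒ three components united in one pot: left C21 trienyl iodide 28 (C12–I), C8 linchpin 7 (C13–Bpin, C13′–I) and right C21 trienyl stannane 45 (C12′–Sn). A base-free Stille coupling forms C12′–C13′, then a Suzuki–Miyaura coupling forms C12–C13 and completes the C50 undecaene.
2. Enabling feature: the symmetric central unit C13(Me)=C14–C15=C15′–C14′=C13′(Me). Each of its methyl-bearing sp2 termini is joined by a single bond to an unbranched E-CH=CH terminus (C11=C12, C11′=C12′), and the only stereocentres (C2, C2′) sit in the two cyclohexene rings, far from the coupling sites.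
3. Each arm: cyclohexenyl triflate + stannyl dienol 9 (Stille, C6–C7), MnO2, then Takai iodo-olefination (left) or stannyl-olefination (right) for C11=C12.
4. Rings: no ring is formed in the route. Both cyclohexene rings are carvone rings ((S)-carvone gives the left ring, made first; (R)-carvone gives the right ring, made second). C2/C2′ are set by trans-selective conjugate addition, after which the isopropenyl relay group is excised. Side chains come from a Wittig reaction (prenyl) and a cross-metathesis (bis-silyloxy unit).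
5. Linchpin 7: (E)-1,2-dichloroethene + two propynes, by two Sonogashira couplings interleaved with two regio-defined syn-hydrometalations (Cu–B, then Zr–H/I2).

Key step: step 27

Remark: the target is read as the all-E (2R,2′S) isomer (carotenoid numbering, primed locants for the diol half). All polyene intermediates are handled under argon in dim light.

**Step 1**
Reactants: 1 (E)-1,2-dichloroethene (5 equiv); 2 propyne
Product: 3 (E)-1-chloropent-1-en-3-yne
Conditions: Pd(PPh3)4 (3 mol %), CuI (6 mol %), n-BuNH2, Et2O, 20 °C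
Reagents that add atoms: none
Why: Sonogashira coupling; the large excess of dichloride and the lower reactivity of the chloroenyne product should limit the reaction to one C–Cl bond, with retention of the E geometry.

**Step 2**
Reactants: 3 (E)-1-chloropent-1-en-3-yne
Product: 4 2-[(2Z,4E)-5-chloropenta-2,4-dien-2-yl]-4,4,5,5-tetramethyl-1,3,2-dioxaborolane
Conditions: B2pin2 (1.1 equiv), CuCl (5 mol %), Xantphos (5 mol %), NaOtBu (10 mol %), MeOH (2 equiv), THF, 20 °C
Reagents that add atoms: bis(pinacolato)diboron, CC1(C)OB(OC1(C)C)B1OC(C)(C)C(C)(C)O1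
Why: Copper-catalysed formal hydroboration of an internal alkyne; syn-borylcupration should place copper next to the chlorovinyl group and boron on the methyl-bearing carbon, and protonolysis by methanol with retention leaves boron trans to the diene chain.

**Step 3**
Reactants: 4 the chlorodienyl boronate; 2 propyne
Product: 5 4,4,5,5-tetramethyl-2-[(2Z,4E)-octa-2,4-dien-6-yn-2-yl]-1,3,2-dioxaborolane
Conditions: PdCl2(PhCN)2 (5 mol %), CuI (10 mol %), piperidine, THF, 20 °C
Reagents that add atoms: none
Why: Sonogashira coupling of an (E)-1-chloro-1,3-diene under amine-promoted conditions; the neutral pinacol boronate does not transmetalate without an oxygen base and the alkene geometries are retained.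

**Step 4**
Reactants: 5 the dienynyl boronate
Product: 7 2-[(2Z,4E,6E)-7-iodoocta-2,4,6-trien-2-yl]-4,4,5,5-tetramethyl-1,3,2-dioxaborolane, via alkenylzirconocene chloride 6 (not isolated)
Conditions: Cp2Zr(H)Cl (1.6 equiv), THF, 20 → 45 °C; then I2 (1.0 equiv), THF, −78 → 0 °C, dark
Reagents that add atoms: iodine, II
Why: Hydrozirconation–iodinolysis with the Schwartz reagent; syn addition of Zr–H, equilibrated by excess reagent to the less hindered methyl-bearing carbon, and iodinolysis with retention should give the (E)-2-iodoalkene terminus, the alkyne reacting much faster than the hindered alkenyl boronate and the diene.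

**Step 5**
Reactants: 8 (E)-3-methylpent-2-en-4-yn-1-ol
Product: 9 (2E,4E)-3-methyl-5-(tributylstannyl)penta-2,4-dien-1-ol
Conditions: Bu3SnH (1.2 equiv), PdCl2(PPh3)2 (2 mol %), THF, 0 °C
Reagents that add atoms: tributyltin hydride, CCCC[SnH](CCCC)CCCC
Why: Palladium-catalysed syn-hydrostannylation of a terminal alkyne; tin adds to the unhindered terminal carbon to give the (E)-alkenylstannane, and any internal regioisomer is removed by chromatography.

**Step 6**
Reactants: 10 dibromomethane; 11 tributyltin chloride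
Product: 13 tributyl(dibromomethyl)stannane, via dibromomethyllithium 12 (not isolated)
Conditions: LDA (1.05 equiv), THF/Et2O, −95 °C; then 11, −95 → −60 °C
Reagents that add atoms: none
Why: Deprotonation of dibromomethane to the lithium carbenoid at very low temperature and its stannylation by the tin chloride (preparation of the reagent for the Hodgson-type stannyl-olefination).

**Step 7**
Reactants: 14 (S)-(+)-carvone; 15 (1,3-dioxolan-2-ylmethyl)magnesium bromide (1.5 equiv, THF solution)
Product: 17 (3R,5S)-3-(1,3-dioxolan-2-ylmethyl)-2,2-dimethyl-5-(prop-1-en-2-yl)cyclohexan-1-one, via magnesium enolate 16 (not isolated)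
Conditions: CuBr·SMe2 (10 mol %), THF, −40 °C; then MeI (5 equiv), DMPU, −40 → 20 °C
Reagents that add atoms: iodomethane, CI
Why: Copper-catalysed conjugate addition of a Grignard reagent followed by C-methylation of the regio-defined enolate; axial attack anti to the C5 isopropenyl group sets C3 trans to it, which is (3R) from (S)-carvone, and alkylation at C2 creates the gem-dimethyl carbon.

**Step 8**
Reactants: 17 the conjugate adduct
Product: 19 (3R)-3-(1,3-dioxolan-2-ylmethyl)-2,2-dimethylcyclohexan-1-one, via methoxy hydroperoxide 18 (not isolated)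
Conditions: O3, MeOH, −78 °C; then FeSO4·7H2O (1.2 equiv), PhSH (1.5 equiv), −78 → 20 °C
Reagents that add atoms: none
Why: Hydrodealkenylation (ozonolysis in methanol, then reductive fragmentation by a divalent iron salt and a thiol); the alkoxy radical from the α-methoxy hydroperoxide loses methyl acetate by β-scission and the C5 ring radical takes a hydrogen atom from benzenethiol, so the relay stereocentre is erased and C3 is untouched.

**Step 9**
Reactants: 19 the dimethyl ketone
Product: 21 (3R)-3-(1,3-dioxolan-2-ylmethyl)-2,2,6-trimethylcyclohexan-1-one (C6 epimers), via lithium enolate 20 (not isolated)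
Conditions: LDA (1.05 equiv), THF, −78 °C; then MeI (1.2 equiv), −78 → 0 °C
Reagents that add atoms: iodomethane, CI
Why: Kinetic enolate alkylation; C6 is the only enolisable position because C2 is quaternary, and the new C6 centre is destroyed in the next step.

**Step 10**
Reactants: 21 the trimethyl ketone
Product: 23 (5R)-5-(1,3-dioxolan-2-ylmethyl)-2,6,6-trimethylcyclohex-1-en-1-yl trifluoromethanesulfonate, via lithium enolate 22 (not isolated)
Conditions: LDA (1.2 equiv), THF, −78 → 0 °C; then PhNTf2 (1.2 equiv), −78 → 20 °C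
Reagents that add atoms: N-phenylbis(trifluoromethanesulfonimide), O=S(=O)(N(c1ccccc1)S(=O)(=O)C(F)(F)F)C(F)(F)F
Why: Enol triflate formation; the tetrasubstituted enolate is the only one possible and O-sulfonylation gives the 2,6,6-trimethylcyclohexenyl triflate type familiar from retinoid chemistry.

**Step 11**
Reactants: 23 the acetal triflate
Product: 24 (5R)-2,6,6-trimethyl-5-(2-oxoethyl)cyclohex-1-en-1-yl trifluoromethanesulfonate
Conditions: 1 M aq. HCl, THF, 40 °C
Reagents that add atoms: water, O
Why: Acid-catalysed acetal hydrolysis; the vinyl triflate is stable to aqueous acid and the stereocentre is β to the aldehyde, so it cannot epimerise.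

**Step 12**
Reactants: 24 the aldehyde triflate
Product: 25 (5R)-2,6,6-trimethyl-5-(3-methylbut-2-en-1-yl)cyclohex-1-en-1-yl trifluoromethanesulfonate
Conditions: i-PrPPh3I (1.4 equiv), n-BuLi (1.35 equiv), THF, 0 °C; then 24, −78 → 20 °C
Reagents that add atoms: isopropyltriphenylphosphonium iodide, CC(C)[P+](c1ccccc1)(c1ccccc1)c1ccccc1.[I-]
Why: Wittig olefination with the non-stabilised isopropylidene ylide gives the prenyl alkene (no E/Z issue), the aldehyde reacting far faster than the vinyl triflate.

**Step 13**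
Reactants: 25 the prenyl triflate; 9 the stannyl dienol (1.2 equiv)
Product: 26 (2E,4E)-3-methyl-5-[(5R)-2,6,6-trimethyl-5-(3-methylbut-2-en-1-yl)cyclohex-1-en-1-yl]penta-2,4-dien-1-ol
Conditions: Pd2(dba)3 (2.5 mol %), AsPh3 (20 mol %), NMP, 60 °C
Reagents that add atoms: none
Why: Stille coupling of a hindered cyclohexenyl triflate with an (E)-dienylstannane under ligand-accelerated conditions, with retention of both alkene geometries; the free allylic alcohol is tolerated.

**Step 14**
Reactants: 26 the left dienol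
Product: 27 (2E,4E)-3-methyl-5-[(5R)-2,6,6-trimethyl-5-(3-methylbut-2-en-1-yl)cyclohex-1-en-1-yl]penta-2,4-dienal
Conditions: MnO2 (15 equiv), CH2Cl2, 20 °C, dark
Reagents that add atoms: none
Why: Chemoselective MnO2 oxidation of the dienylic primary alcohol to the dienal without touching the isolated prenyl alkene.

**Step 15**
Reactants: 27 the left dienal
Product: 28 (5R)-1-[(1E,3E,5E)-6-iodo-3-methylhexa-1,3,5-trien-1-yl]-2,6,6-trimethyl-5-(3-methylbut-2-en-1-yl)cyclohex-1-ene
Conditions: CHI3 (2 equiv), CrCl2 (6 equiv), THF/1,4-dioxane, 0 → 20 °C, dark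
Reagents that add atoms: iodoform, IC(I)I
Why: Takai iodo-olefination; the geminal dichromium species adds to the aldehyde carbonyl and elimination should give the (E)-alkenyl iodide at C11=C12.

**Step 16**
Reactants: 29 (R)-(−)-carvone; 15 (1,3-dioxolan-2-ylmethyl)magnesium bromide (1.5 equiv, THF solution)
Product: 31 (3S,5R)-3-(1,3-dioxolan-2-ylmethyl)-2,2-dimethyl-5-(prop-1-en-2-yl)cyclohexan-1-one, via magnesium enolate 30 (not isolated)
Conditions: CuBr·SMe2 (10 mol %), THF, −40 °C; then MeI (5 equiv), DMPU, −40 → 20 °C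
Reagents that add atoms: iodomethane, CI
Why: Copper-catalysed conjugate addition and enolate C-methylation as in step 7; attack anti to the C5 isopropenyl group of the enantiomeric enone sets (3S).

**Step 17**
Reactants: 31 the conjugate adduct
Product: 33 (3S)-3-(1,3-dioxolan-2-ylmethyl)-2,2-dimethylcyclohexan-1-one, via methoxy hydroperoxide 32 (not isolated)
Conditions: O3, MeOH, −78 °C; then FeSO4·7H2O (1.2 equiv), PhSH (1.5 equiv), −78 → 20 °C
Reagents that add atoms: none
Why: Hydrodealkenylation as in step 8 (ozonolysis, β-scission of the alkoxy radical, hydrogen-atom transfer from the thiol), which removes the relay group and leaves C3 untouched.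

**Step 18**
Reactants: 33 the dimethyl ketone
Product: 35 (3S)-3-(1,3-dioxolan-2-ylmethyl)-2,2,6-trimethylcyclohexan-1-one (C6 epimers), via lithium enolate 34 (not isolated)
Conditions: LDA (1.05 equiv), THF, −78 °C; then MeI (1.2 equiv), −78 → 0 °C
Reagents that add atoms: iodomethane, CI
Why: Kinetic enolate alkylation at C6, the only enolisable position.

**Step 19**
Reactants: 35 the trimethyl ketone
Product: 37 (5S)-5-(1,3-dioxolan-2-ylmethyl)-2,6,6-trimethylcyclohex-1-en-1-yl trifluoromethanesulfonate, via lithium enolate 36 (not isolated)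
Conditions: LDA (1.2 equiv), THF, −78 → 0 °C; then PhNTf2 (1.2 equiv), −78 → 20 °C
Reagents that add atoms: N-phenylbis(trifluoromethanesulfonimide), O=S(=O)(N(c1ccccc1)S(=O)(=O)C(F)(F)F)C(F)(F)F
Why: Enol triflate formation from the only possible (tetrasubstituted) enolate.

**Step 20**
Reactants: 37 the acetal triflate
Product: 38 (5S)-2,6,6-trimethyl-5-(2-oxoethyl)cyclohex-1-en-1-yl trifluoromethanesulfonate
Conditions: 1 M aq. HCl, THF, 40 °C
Reagents that add atoms: water, O
Why: Acid-catalysed acetal hydrolysis; triflate and stereocentre are unaffected.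

**Step 21**
Reactants: 38 the aldehyde triflate
Product: 39 (5S)-2,6,6-trimethyl-5-(prop-2-en-1-yl)cyclohex-1-en-1-yl trifluoromethanesulfonate
Conditions: Ph3PCH3Br (1.3 equiv), KOtBu (1.25 equiv), THF, 0 °C; then 38, 0 → 20 °C
Reagents that add atoms: methyltriphenylphosphonium bromide, C[P+](c1ccccc1)(c1ccccc1)c1ccccc1.[Br-]
Why: Wittig methylenation of the aldehyde; the vinyl triflate is inert to the ylide.

**Step 22**
Reactants: 40 2-methylidenepropane-1,3-diol
Product: 41 2-methylidenepropane-1,3-diol bis(tert-butyldimethylsilyl) ether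
Conditions: TBSCl (2.3 equiv), imidazole (4 equiv), DMF, 20 °C
Reagents that add atoms: tert-butyldimethylsilyl chloride, CC(C)(C)[Si](C)(C)Cl
Why: Standard silylation of both primary alcohols; silyl ethers are chosen because allylic esters could ionise under the later palladium couplings.

**Step 23**
Reactants: 39 the allyl triflate; 41 the bis-silyl alkene (5 equiv)
Product: 42 (5S)-5-{4-[(tert-butyldimethylsilyl)oxy]-3-{[(tert-butyldimethylsilyl)oxy]methyl}but-2-en-1-yl}-2,6,6-trimethylcyclohex-1-en-1-yl trifluoromethanesulfonate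
Conditions: second-generation Hoveyda–Grubbs catalyst (10 mol %), CH2Cl2, 40 °C
Reagents that add atoms: none
Why: Olefin cross-metathesis of a terminal alkene with a symmetrical 1,1-disubstituted alkene used in excess; the two substituents of the new trisubstituted alkene are identical, so there is no geometry to control, and the tetrasubstituted enol triflate alkene should not react.

**Step 24**
Reactants: 42 the bis-silyloxy triflate; 9 the stannyl dienol (1.2 equiv)
Product: 43 (2E,4E)-5-[(5S)-5-{4-[(tert-butyldimethylsilyl)oxy]-3-{[(tert-butyldimethylsilyl)oxy]methyl}but-2-en-1-yl}-2,6,6-trimethylcyclohex-1-en-1-yl]-3-methylpenta-2,4-dien-1-ol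
Conditions: Pd2(dba)3 (2.5 mol %), AsPh3 (20 mol %), NMP, 60 °C
Reagents that add atoms: none
Why: Stille coupling of the hindered cyclohexenyl triflate with the (E)-dienylstannane as in step 13; allylic silyl ethers are inert to zerovalent palladium.

**Step 25**
Reactants: 43 the right dienol
Product: 44 (2E,4E)-5-[(5S)-5-{4-[(tert-butyldimethylsilyl)oxy]-3-{[(tert-butyldimethylsilyl)oxy]methyl}but-2-en-1-yl}-2,6,6-trimethylcyclohex-1-en-1-yl]-3-methylpenta-2,4-dienal
Conditions: MnO2 (15 equiv), CH2Cl2, 20 °C, dark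
Reagents that add atoms: none
Why: MnO2 oxidation of the only free (dienylic) alcohol; the two other allylic oxygens are silylated.

**Step 26**
Reactants: 44 the right dienal; 13 tributyl(dibromomethyl)stannane (2 equiv)
Product: 45 tributyl[(1E,3E,5E)-6-[(5S)-5-{4-[(tert-butyldimethylsilyl)oxy]-3-{[(tert-butyldimethylsilyl)oxy]methyl}but-2-en-1-yl}-2,6,6-trimethylcyclohex-1-en-1-yl]-4-methylhexa-1,3,5-trien-1-yl]stannane
Conditions: CrCl2 (8 equiv), LiI (4 equiv), THF/DMF, 20 °C, dark
Reagents that add atoms: none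
Why: Chromium-mediated stannyl-olefination (Hodgson variant of the Takai reaction), which should convert the aldehyde into the (E)-alkenylstannane at C11′=C12′; silyl ethers and the polyene are inert to divalent chromium.

**Step 27**
Reactants: 45 the right trienyl stannane (1.05 equiv); 7 the iodo-boryl C8 linchpin (1.00 equiv); 28 the left trienyl iodide (1.0 equiv)
Product: 47 the bis(tert-butyldimethylsilyl) ether of the target (all-E, 2R,2′S), via heptaenyl boronate 46 (not isolated)
Conditions: 45 + 7, Pd2(dba)3 (5 mol %), AsPh3 (20 mol %), degassed DMF/THF, 30 °C, dark; then 28, Pd(dppf)Cl2 (5 mol %), 3 M aq. Cs2CO3 (3 equiv), 40 °C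
Reagents that add atoms: none
Why: Zerovalent palladium inserts into the C13′–I bond of 7, stannane 45 transmetalates without base and reductive elimination forms C12′–C13′, giving boronate 46 whose neutral boron cannot transmetalate; aqueous carbonate then turns the pinacol boronate into a borate, which transmetalates to the palladium complex formed from iodide 28, and reductive elimination forms the C12–C13 bond that joins the C21 and C29 halves. The closest known reaction type is the one-pot Stille/Suzuki–Miyaura union of two alkenyl partners through a bifunctional alkenyl boronate linchpin, as used in polyene synthesis. No ring is closed and no stereocentre is created; C2 and C2′ lie in the rings, remote from the reacting carbons. In one operation the step assembles the whole C50 skeleton and its eleven conjugated double bonds from C21 + C8 + C21 pieces. It needs chemoselectivity (tin before boron), single use of each linchpin terminus and retention of every E geometry. These are secured, respectively, by the absence of base in the first stage, by the iodide/boronate polarity of 7 with 45 in slight excess so that no iodide of 7 survives into the basic stage, and by the stereoretentive oxidative addition, transmetalation and reductive elimination at sp2 carbon under mild conditions in the dark.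

**Step 28**
Reactants: 47 the bis-TBS ether
Product: 48 CNP0213288.1, (all-E,2R,2′S)-2′-[4-hydroxy-3-(hydroxymethyl)but-2-en-1-yl]-2-(3-methylbut-2-en-1-yl)-β,β-carotene
Conditions: TBAF (3 equiv), THF, 0 → 20 °C, argon, dark
Reagents that add atoms: none
Why: Fluoride-mediated cleavage of the two primary silyl ethers under non-acidic, non-oxidising conditions that should leave the polyene geometry and both stereocentres untouched.

**Compound list**
1 | (E)-1,2-dichloroethene | Cl/C=C/Cl | starting material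
2 | propyne | CC#C | starting material
3 | (E)-1-chloropent-1-en-3-yne | CC#C/C=C/Cl | intermediate
4 | 2-[(2Z,4E)-5-chloropenta-2,4-dien-2-yl]-4,4,5,5-tetramethyl-1,3,2-dioxaborolane | CC1(C)OB(OC1(C)C)/C(C)=C/C=C/Cl | intermediate
5 | 4,4,5,5-tetramethyl-2-[(2Z,4E)-octa-2,4-dien-6-yn-2-yl]-1,3,2-dioxaborolane | CC1(C)OB(OC1(C)C)/C(C)=C/C=C/C#CC | intermediate
6 | chlorobis(cyclopentadienyl)[(2E,4E,6Z)-7-(4,4,5,5-tetramethyl-1,3,2-dioxaborolan-2-yl)octa-2,4,6-trien-2-yl]zirconium (formed in the flask) | CC1(C)OB(OC1(C)C)/C(C)=C/C=C/C=C(C)/[Zr](Cl)(C1C=CC=C1)C1C=CC=C1 | intermediate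
7 | 2-[(2Z,4E,6E)-7-iodoocta-2,4,6-trien-2-yl]-4,4,5,5-tetramethyl-1,3,2-dioxaborolane (C8 linchpin) | CC1(C)OB(OC1(C)C)/C(C)=C/C=C/C=C(C)/I | intermediate
8 | (E)-3-methylpent-2-en-4-yn-1-ol | C#C/C(C)=C/CO | starting material
9 | (2E,4E)-3-methyl-5-(tributylstannyl)penta-2,4-dien-1-ol | CCCC[Sn](CCCC)(CCCC)/C=C/C(C)=C/CO | intermediate
10 | dibromomethane | BrCBr | starting material
11 | tributyltin chloride | CCCC[Sn](Cl)(CCCC)CCCC | starting material
12 | dibromomethyllithium (formed in the flask) | [Li]C(Br)Br | intermediate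
13 | tributyl(dibromomethyl)stannane | CCCC[Sn](CCCC)(CCCC)C(Br)Br | intermediate
14 | (S)-(+)-carvone | CC1=CC[C@@H](CC1=O)C(C)=C | starting material
15 | (1,3-dioxolan-2-ylmethyl)magnesium bromide | Br[Mg]CC1OCCO1 | starting material
16 | bromomagnesium enolate of the (3R,5S) conjugate adduct (formed in the flask) | Br[Mg]OC1=C(C)[C@@H](CC2OCCO2)C[C@H](C(C)=C)C1 | intermediate
17 | (3R,5S)-3-(1,3-dioxolan-2-ylmethyl)-2,2-dimethyl-5-(prop-1-en-2-yl)cyclohexan-1-one | O=C1C(C)(C)[C@@H](CC2OCCO2)C[C@H](C(C)=C)C1 | intermediate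
18 | (3R,5S)-3-(1,3-dioxolan-2-ylmethyl)-5-(1-hydroperoxy-1-methoxyethyl)-2,2-dimethylcyclohexan-1-one (formed in the flask) | O=C1C(C)(C)[C@@H](CC2OCCO2)C[C@H](C(C)(OC)OO)C1 | intermediate
19 | (3R)-3-(1,3-dioxolan-2-ylmethyl)-2,2-dimethylcyclohexan-1-one | O=C1C(C)(C)[C@@H](CC2OCCO2)CCC1 | intermediate
20 | lithium enolate of 19 (formed in the flask) | [Li]OC1=CCC[C@H](CC2OCCO2)C1(C)C | intermediate
21 | (3R)-3-(1,3-dioxolan-2-ylmethyl)-2,2,6-trimethylcyclohexan-1-one (C6 epimers) | O=C1C(C)(C)[C@@H](CC2OCCO2)CCC1C | intermediate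
22 | lithium enolate of 21 (formed in the flask) | [Li]OC1=C(C)CC[C@H](CC2OCCO2)C1(C)C | intermediate
23 | (5R)-5-(1,3-dioxolan-2-ylmethyl)-2,6,6-trimethylcyclohex-1-en-1-yl trifluoromethanesulfonate | CC1=C(OS(=O)(=O)C(F)(F)F)C(C)(C)[C@@H](CC2OCCO2)CC1 | intermediate
24 | (5R)-2,6,6-trimethyl-5-(2-oxoethyl)cyclohex-1-en-1-yl trifluoromethanesulfonate | CC1=C(OS(=O)(=O)C(F)(F)F)C(C)(C)[C@@H](CC=O)CC1 | intermediate
25 | (5R)-2,6,6-trimethyl-5-(3-methylbut-2-en-1-yl)cyclohex-1-en-1-yl trifluoromethanesulfonate | CC1=C(OS(=O)(=O)C(F)(F)F)C(C)(C)[C@@H](CC=C(C)C)CC1 | intermediate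
26 | (2E,4E)-3-methyl-5-[(5R)-2,6,6-trimethyl-5-(3-methylbut-2-en-1-yl)cyclohex-1-en-1-yl]penta-2,4-dien-1-ol | CC(C)=CC[C@H]1CCC(C)=C(/C=C/C(C)=C/CO)C1(C)C | intermediate
27 | (2E,4E)-3-methyl-5-[(5R)-2,6,6-trimethyl-5-(3-methylbut-2-en-1-yl)cyclohex-1-en-1-yl]penta-2,4-dienal | CC(C)=CC[C@H]1CCC(C)=C(/C=C/C(C)=C/C=O)C1(C)C | intermediate
28 | (5R)-1-[(1E,3E,5E)-6-iodo-3-methylhexa-1,3,5-trien-1-yl]-2,6,6-trimethyl-5-(3-methylbut-2-en-1-yl)cyclohex-1-ene | CC(C)=CC[C@H]1CCC(C)=C(/C=C/C(C)=C/C=C/I)C1(C)C | intermediate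
29 | (R)-(−)-carvone | CC1=CC[C@H](CC1=O)C(C)=C | starting material
30 | bromomagnesium enolate of the (3S,5R) conjugate adduct (formed in the flask) | Br[Mg]OC1=C(C)[C@H](CC2OCCO2)C[C@@H](C(C)=C)C1 | intermediate
31 | (3S,5R)-3-(1,3-dioxolan-2-ylmethyl)-2,2-dimethyl-5-(prop-1-en-2-yl)cyclohexan-1-one | O=C1C(C)(C)[C@H](CC2OCCO2)C[C@@H](C(C)=C)C1 | intermediate
32 | (3S,5R)-3-(1,3-dioxolan-2-ylmethyl)-5-(1-hydroperoxy-1-methoxyethyl)-2,2-dimethylcyclohexan-1-one (formed in the flask) | O=C1C(C)(C)[C@H](CC2OCCO2)C[C@@H](C(C)(OC)OO)C1 | intermediate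
33 | (3S)-3-(1,3-dioxolan-2-ylmethyl)-2,2-dimethylcyclohexan-1-one | O=C1C(C)(C)[C@H](CC2OCCO2)CCC1 | intermediate
34 | lithium enolate of 33 (formed in the flask) | [Li]OC1=CCC[C@@H](CC2OCCO2)C1(C)C | intermediate
35 | (3S)-3-(1,3-dioxolan-2-ylmethyl)-2,2,6-trimethylcyclohexan-1-one (C6 epimers) | O=C1C(C)(C)[C@H](CC2OCCO2)CCC1C | intermediate
36 | lithium enolate of 35 (formed in the flask) | [Li]OC1=C(C)CC[C@@H](CC2OCCO2)C1(C)C | intermediate
37 | (5S)-5-(1,3-dioxolan-2-ylmethyl)-2,6,6-trimethylcyclohex-1-en-1-yl trifluoromethanesulfonate | CC1=C(OS(=O)(=O)C(F)(F)F)C(C)(C)[C@H](CC2OCCO2)CC1 | intermediate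
38 | (5S)-2,6,6-trimethyl-5-(2-oxoethyl)cyclohex-1-en-1-yl trifluoromethanesulfonate | CC1=C(OS(=O)(=O)C(F)(F)F)C(C)(C)[C@H](CC=O)CC1 | intermediate
39 | (5S)-2,6,6-trimethyl-5-(prop-2-en-1-yl)cyclohex-1-en-1-yl trifluoromethanesulfonate | CC1=C(OS(=O)(=O)C(F)(F)F)C(C)(C)[C@H](CC=C)CC1 | intermediate
40 | 2-methylidenepropane-1,3-diol | C=C(CO)CO | starting material
41 | 2-methylidenepropane-1,3-diol bis(tert-butyldimethylsilyl) ether | C=C(CO[Si](C)(C)C(C)(C)C)CO[Si](C)(C)C(C)(C)C | intermediate
42 | (5S)-5-{4-[(tert-butyldimethylsilyl)oxy]-3-{[(tert-butyldimethylsilyl)oxy]methyl}but-2-en-1-yl}-2,6,6-trimethylcyclohex-1-en-1-yl trifluoromethanesulfonate | CC1=C(OS(=O)(=O)C(F)(F)F)C(C)(C)[C@H](CC=C(CO[Si](C)(C)C(C)(C)C)CO[Si](C)(C)C(C)(C)C)CC1 | intermediate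
43 | (2E,4E)-5-[(5S)-5-{4-[(tert-butyldimethylsilyl)oxy]-3-{[(tert-butyldimethylsilyl)oxy]methyl}but-2-en-1-yl}-2,6,6-trimethylcyclohex-1-en-1-yl]-3-methylpenta-2,4-dien-1-ol | OC/C=C(C)/C=C/C1=C(C)CC[C@@H](CC=C(CO[Si](C)(C)C(C)(C)C)CO[Si](C)(C)C(C)(C)C)C1(C)C | intermediate
44 | (2E,4E)-5-[(5S)-5-{4-[(tert-butyldimethylsilyl)oxy]-3-{[(tert-butyldimethylsilyl)oxy]methyl}but-2-en-1-yl}-2,6,6-trimethylcyclohex-1-en-1-yl]-3-methylpenta-2,4-dienal | O=C/C=C(C)/C=C/C1=C(C)CC[C@@H](CC=C(CO[Si](C)(C)C(C)(C)C)CO[Si](C)(C)C(C)(C)C)C1(C)C | intermediate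
45 | tributyl[(1E,3E,5E)-6-[(5S)-5-{4-[(tert-butyldimethylsilyl)oxy]-3-{[(tert-butyldimethylsilyl)oxy]methyl}but-2-en-1-yl}-2,6,6-trimethylcyclohex-1-en-1-yl]-4-methylhexa-1,3,5-trien-1-yl]stannane | CCCC[Sn](CCCC)(CCCC)/C=C/C=C(C)/C=C/C1=C(C)CC[C@@H](CC=C(CO[Si](C)(C)C(C)(C)C)CO[Si](C)(C)C(C)(C)C)C1(C)C | intermediate
46 | C29 heptaenyl pinacol boronate, boron on C13 (formed in the flask) | CC1(C)OB(OC1(C)C)/C(C)=C/C=C/C=C(C)/C=C/C=C(C)/C=C/C1=C(C)CC[C@@H](CC=C(CO[Si](C)(C)C(C)(C)C)CO[Si](C)(C)C(C)(C)C)C1(C)C | intermediate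
47 | bis(tert-butyldimethylsilyl) ether of the target (all-E, 2R,2′S) | CC(C)=CC[C@H]1CCC(C)=C(/C=C/C(C)=C/C=C/C(C)=C/C=C/C=C(C)/C=C/C=C(C)/C=C/C2=C(C)CC[C@@H](CC=C(CO[Si](C)(C)C(C)(C)C)CO[Si](C)(C)C(C)(C)C)C2(C)C)C1(C)C | intermediate
48 | CNP0213288.1, (all-E,2R,2′S)-2′-[4-hydroxy-3-(hydroxymethyl)but-2-en-1-yl]-2-(3-methylbut-2-en-1-yl)-β,β-carotene | CC(C)=CC[C@H]1CCC(C)=C(/C=C/C(C)=C/C=C/C(C)=C/C=C/C=C(C)/C=C/C=C(C)/C=C/C2=C(C)CC[C@@H](CC=C(CO)CO)C2(C)C)C1(C)C | target

**Totals**
Total step count: 28. Longest linear sequence: 12 steps (16, 17, 18, 19, 20, 21, 23, 24, 25, 26, 27, 28, from (R)-carvone).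

**Steps most likely to fail**

Step 27. What may go wrong is protodeboronation or E/Z scrambling of the heptaenyl boronate while it waits for the second coupling, or premature boron-to-palladium transfer that leads to oligomers. The fallback reverses the order of bond formation and keeps boron on a small, robust piece. It sets out from dienynyl boronate 5 and iodide 28. A Suzuki–Miyaura coupling (Pd(dppf)Cl2, aq. Cs2CO3, THF, 40 °C) forms the C12–C13 bond first and should give the left-hand C29 hexaenyne F1. Hydrozirconation with Cp2Zr(H)Cl gives the alkenylzirconocene chloride F2, which is not isolated, and iodinolysis at low temperature gives the heptaenyl iodide F3. A base-free Stille coupling of F3 with stannane 45 (Pd2(dba)3, AsPh3, DMF) returns to the route at 47.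

Step 23. What may go wrong is slow turnover with the bulky 1,1-disubstituted partner, so that homodimerisation of the allyl compound and catalyst decay win. The fallback builds the same alkene by carbonyl olefination and sets out from aldehyde 38. Reduction with NaBH4 in MeOH gives the primary alcohol F4, I2/PPh3/imidazole gives the primary iodide F5, and heating with PPh3 in MeCN gives the phosphonium iodide F6. Deprotonation with NaHMDS gives the ylide F7, which is not isolated, and its Wittig reaction with commercial 1,3-bis(tert-butyldimethylsilyloxy)propan-2-one returns to the route at 42.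

Step 2. What may go wrong is borylcupration with the opposite regiochemistry (boron next to the alkene), or copper-mediated loss of the vinylic chloride. The fallback installs boron by C–I borylation instead and sets out from chloroenyne 3. Hydrozirconation with Cp2Zr(H)Cl gives the alkenylzirconocene chloride F8, which is not isolated, and iodinolysis gives (1E,3E)-1-chloro-4-iodopenta-1,3-diene F9. A Miyaura borylation that is chemoselective for C–I over C–Cl (B2pin2, PdCl2(dppf), KOPh, toluene, 50 °C), with retention of geometry, returns to the route at 4.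

**Further compounds**
F1 | step 27 | (5R)-1-[(1E,3E,5E,7E,9E)-3,7-dimethyltrideca-1,3,5,7,9-pentaen-11-yn-1-yl]-2,6,6-trimethyl-5-(3-methylbut-2-en-1-yl)cyclohex-1-ene | CC(C)=CC[C@H]1CCC(C)=C(/C=C/C(C)=C/C=C/C(C)=C/C=C/C#CC)C1(C)C
F2 | step 27 | alkenylzirconocene chloride from hydrozirconation of F1 (zirconium on C13′) | CC(C)=CC[C@H]1CCC(C)=C(/C=C/C(C)=C/C=C/C(C)=C/C=C/C=C(C)/[Zr](Cl)(C2C=CC=C2)C2C=CC=C2)C1(C)C
F3 | step 27 | (5R)-1-[(1E,3E,5E,7E,9E,11E)-12-iodo-3,7-dimethyltrideca-1,3,5,7,9,11-hexaen-1-yl]-2,6,6-trimethyl-5-(3-methylbut-2-en-1-yl)cyclohex-1-ene | CC(C)=CC[C@H]1CCC(C)=C(/C=C/C(C)=C/C=C/C(C)=C/C=C/C=C(C)/I)C1(C)C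
F4 | step 23 | (5S)-5-(2-hydroxyethyl)-2,6,6-trimethylcyclohex-1-en-1-yl trifluoromethanesulfonate | CC1=C(OS(=O)(=O)C(F)(F)F)C(C)(C)[C@H](CCO)CC1
F5 | step 23 | (5S)-5-(2-iodoethyl)-2,6,6-trimethylcyclohex-1-en-1-yl trifluoromethanesulfonate | CC1=C(OS(=O)(=O)C(F)(F)F)C(C)(C)[C@H](CCI)CC1
F6 | step 23 | triphenyl{2-[(1S)-2,2,4-trimethyl-3-(trifluoromethanesulfonyloxy)cyclohex-3-en-1-yl]ethyl}phosphonium iodide | CC1=C(OS(=O)(=O)C(F)(F)F)C(C)(C)[C@H](CC[P+](c2ccccc2)(c2ccccc2)c2ccccc2)CC1.[I-]
F7 | step 23 | ylide of F6 (formed in the flask) | CC1=C(OS(=O)(=O)C(F)(F)F)C(C)(C)[C@H](CC=P(c2ccccc2)(c2ccccc2)c2ccccc2)CC1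
F8 | step 2 | chlorobis(cyclopentadienyl)[(2E,4E)-5-chloropenta-2,4-dien-2-yl]zirconium (formed in the flask) | Cl[Zr](C1C=CC=C1)(C1C=CC=C1)/C(C)=C/C=C/Cl
F9 | step 2 | (1E,3E)-1-chloro-4-iodopenta-1,3-diene | I/C(C)=C/C=C/Cl
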